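## Retrosynthetic overview

1. The target comes from a macrocyclic epoxy alcohol by Mitsunobu esterification with inversion at the carbinol carbon, cross-metathesis of an allyl group to build the hydroxylated side chain, and desilylation.
2. The 11-membered carbocycle is closed last, by an electrochemical chromium/nickel alkenyl–aldehyde coupling of an acyclic iodoalkene carrying an α-quaternary epoxy aldehyde.
3. The oxirane is made just before ring closure by hydroxyl-directed epoxidation of a glycerate-derived allylic 1,2-diol; glycol cleavage then removes the steering carbinol and exposes the aldehyde.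
4. The open chain is joined by Horner–Wadsworth–Emmons olefination of a fragment A aldehyde with a fragment B phosphonate. Fragment A carries the quaternary carbon, set by double alkylation of the L-glutamic-acid-derived trityl lactone. Fragment B comes from methyl (R)-glycerate acetonide through alkyne carboalumination.
5. Ring order: oxirane first, carbocycle second.

Assumption: target ring atoms are numbered C1 (ester-bearing carbinol), C2=C3, C4 (quaternary), C5, C6=C7, C8, C9, C10 and C11 (oxirane carbons, C11 bearing methyl), and this numbering is used in the comments for all intermediates; compounds 1, 10, 16, 25, 27 and all reagents are bought.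

## Route

**Step 1**
Reactants: 1 (5S)-5-[(triphenylmethoxy)methyl]oxolan-2-one
Product: 2 (3R,5S)-3-methyl-5-[(triphenylmethoxy)methyl]oxolan-2-one
Conditions: LiN(iPr)2 (1.1 equiv), THF, −78 °C; MeI, −78 → −40 °C
Reagents that add atoms: iodomethane, CI
Why: Lithium enolate alkylation in which MeI enters trans to the trityloxymethyl group (1,3-induction); this centre is re-enolised in step 2, so its ratio does not matter.

**Step 2**
Reactants: 2 (3R,5S)-3-methyl-5-[(triphenylmethoxy)methyl]oxolan-2-one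
Product: 3 (3R,5S)-3-methyl-3-(prop-2-en-1-yl)-5-[(triphenylmethoxy)methyl]oxolan-2-one
Conditions: LiN(iPr)2 (1.2 equiv), THF, −78 °C; allyl bromide, DMPU, −78 → −20 °C
Reagents that add atoms: allyl bromide, C=CCBr
Why: Second enolate alkylation in which allyl bromide attacks the planar enolate anti to the trityloxymethyl group, so the later-introduced group ends trans and the quaternary carbon (target C4, R) is fixed by the glutamic-acid-derived centre.

**Step 3**
Reactants: 3 (3R,5S)-3-methyl-3-(prop-2-en-1-yl)-5-[(triphenylmethoxy)methyl]oxolan-2-one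
Product: 5 (2S,4R)-4-ethynyl-4-methyl-1-(triphenylmethoxy)hept-6-en-2-ol, via lactol 4 (not isolated)
Conditions: iBu2AlH (1.2 equiv), CH2Cl2, −78 °C; then MeOH, K2CO3, dimethyl (1-diazo-2-oxopropyl)phosphonate, 0 → 25 °C
Reagents that add atoms: dimethyl (1-diazo-2-oxopropyl)phosphonate (Ohira–Bestmann reagent), CC(=O)C(=[N+]=[N-])P(=O)(OC)OC
Why: iBu2AlH stops at the lactol, whose ring-opened hydroxy aldehyde undergoes Seyferth–Gilbert homologation (Ohira–Bestmann variant) under carbonate/methanol; the quaternary α-carbon cannot epimerise.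

**Step 4**
Reactants: 5 (2S,4R)-4-ethynyl-4-methyl-1-(triphenylmethoxy)hept-6-en-2-ol
Product: 7 (2S,4R,5E)-6-iodo-4-methyl-4-(prop-2-en-1-yl)-1-(triphenylmethoxy)hex-5-en-2-ol, via vinylstannane 6 (not isolated)
Conditions: Bu3SnH (1.2 equiv), PdCl2(PPh3)2 (2 mol %), THF, 0 °C; then I2 (1.2 equiv), CH2Cl2, 0 °C
Reagents that add atoms: tributyltin hydride (tin stays only in 6), CCCC[SnH](CCCC)CCCC; iodine, II
Why: Palladium-catalysed syn-hydrostannation puts tin on the terminal carbon because the quaternary neighbour blocks the internal position, and iododestannylation with retention gives the (E)-iodoalkene while the isolated terminal alkene is untouched.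

**Step 5**
Reactants: 7 (2S,4R,5E)-6-iodo-4-methyl-4-(prop-2-en-1-yl)-1-(triphenylmethoxy)hex-5-en-2-ol
Product: 9 (3R,4E)-5-iodo-3-methyl-3-(prop-2-en-1-yl)pent-4-enal, via diol 8 (not isolated)
Conditions: TsOH·H2O (10 mol %), MeOH/CH2Cl2, 0 → 25 °C; NaHCO3, concentrate; then NaIO4, THF/H2O, 0 °C
Reagents that add atoms: none
Why: Acid methanolysis of the trityl ether followed by Malaprade glycol cleavage turns the former lactone carbinol into the C6 aldehyde; the stereocentre lost here has already set C4.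

**Step 6**
Reactants: 10 methyl (4R)-2,2-dimethyl-1,3-dioxolane-4-carboxylate
Product: 12 (4S)-4-ethynyl-2,2-dimethyl-1,3-dioxolane, via aldehyde 11 (not isolated)
Conditions: iBu2AlH (1.1 equiv), CH2Cl2, −78 °C; then MeOH, K2CO3, dimethyl (1-diazo-2-oxopropyl)phosphonate, 0 → 25 °C
Reagents that add atoms: dimethyl (1-diazo-2-oxopropyl)phosphonate (Ohira–Bestmann reagent), CC(=O)C(=[N+]=[N-])P(=O)(OC)OC
Why: One-pot half-reduction and Seyferth–Gilbert homologation (Ohira–Bestmann variant) in which the α-alkoxy aldehyde is never isolated and is not epimerised by the mild carbonate conditions.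

**Step 7**
Reactants: 12 (4S)-4-ethynyl-2,2-dimethyl-1,3-dioxolane
Product: 14 (3E)-4-[(4S)-2,2-dimethyl-1,3-dioxolan-4-yl]pent-3-en-1-ol, via alkenylalane 13 (not isolated)
Conditions: Me3Al (3 equiv), Cp2ZrCl2 (20 mol %), H2O (1.5 equiv), CH2Cl2, −25 °C; evaporate; n-BuLi, THF/hexane, −78 °C; oxirane, −78 → 0 °C
Reagents that add atoms: trimethylaluminium, C[Al](C)C; oxirane, C1CO1
Why: Negishi zirconium-catalysed methylalumination (water-accelerated variant) adds methyl and aluminium syn with methyl on the internal carbon, and the derived alanate opens oxirane with retention, so the new two-carbon arm ends cis to the methyl group, giving the (E)-trisubstituted C10=C11 alkene.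

**Step 8**
Reactants: 14 (3E)-4-[(4S)-2,2-dimethyl-1,3-dioxolan-4-yl]pent-3-en-1-ol
Product: 15 (4S)-4-[(2E)-5-iodopent-2-en-2-yl]-2,2-dimethyl-1,3-dioxolane
Conditions: I2, PPh3, imidazole, CH2Cl2, 0 °C
Reagents that add atoms: iodine, II
Why: Appel-type iodination of an unhindered primary alcohol under neutral conditions that leave the acetonide and the alkene geometry intact.

**Step 9**
Reactants: 15 (4S)-4-[(2E)-5-iodopent-2-en-2-yl]-2,2-dimethyl-1,3-dioxolane; 16 methyl 2-(dimethoxyphosphoryl)acetate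
Product: 17 methyl (5E)-2-(dimethoxyphosphoryl)-6-[(4S)-2,2-dimethyl-1,3-dioxolan-4-yl]hept-5-enoate (both C2 epimers)
Conditions: 16 (2 equiv), NaH (1.9 equiv), DMF, 0 °C; then 15, 50 °C
Reagents that add atoms: none
Why: SN2 C-alkylation of the sodium phosphonoacetate by a primary iodide, with excess phosphonate suppressing dialkylation.

**Step 10**
Reactants: 17 methyl (5E)-2-(dimethoxyphosphoryl)-6-[(4S)-2,2-dimethyl-1,3-dioxolan-4-yl]hept-5-enoate; 9 (3R,4E)-5-iodo-3-methyl-3-(prop-2-en-1-yl)pent-4-enal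
Product: 18 methyl (2E,5R,6E)-2-{(3E)-4-[(4S)-2,2-dimethyl-1,3-dioxolan-4-yl]pent-3-en-1-yl}-7-iodo-5-methyl-5-(prop-2-en-1-yl)hepta-2,6-dienoate
Conditions: 17 (1.2 equiv), NaH, THF, 0 °C; then 9, 0 → 25 °C (E:Z about 9:1, minor isomer removed)
Reagents that add atoms: none
Why: Horner–Wadsworth–Emmons olefination of an unhindered aldehyde with an α-alkyl phosphonoacetate gives the thermodynamically favoured (E)-enoate with the ester trans to C5, which is the C6=C7 geometry of the target.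

**Step 11**
Reactants: 18 methyl (2E,5R,6E)-2-{(3E)-4-[(4S)-2,2-dimethyl-1,3-dioxolan-4-yl]pent-3-en-1-yl}-7-iodo-5-methyl-5-(prop-2-en-1-yl)hepta-2,6-dienoate
Product: 19 (2E,5R,6E)-2-{(3E)-4-[(4S)-2,2-dimethyl-1,3-dioxolan-4-yl]pent-3-en-1-yl}-7-iodo-5-methyl-5-(prop-2-en-1-yl)hepta-2,6-dien-1-ol
Conditions: iBu2AlH (2.5 equiv), CH2Cl2, −78 °C; sodium potassium tartrate work-up
Reagents that add atoms: none
Why: 1,2-Reduction of the enoate by iBu2AlH gives the allylic alcohol without touching the iodoalkene, acetonide or alkene geometry.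

**Step 12**
Reactants: 19 (2E,5R,6E)-2-{(3E)-4-[(4S)-2,2-dimethyl-1,3-dioxolan-4-yl]pent-3-en-1-yl}-7-iodo-5-methyl-5-(prop-2-en-1-yl)hepta-2,6-dien-1-ol
Product: 20 tert-butyldiphenylsilyl ether of 19, tert-butyl{[(2E,5R,6E)-2-{(3E)-4-[(4S)-2,2-dimethyl-1,3-dioxolan-4-yl]pent-3-en-1-yl}-7-iodo-5-methyl-5-(prop-2-en-1-yl)hepta-2,6-dien-1-yl]oxy}diphenylsilane
Conditions: t-BuPh2SiCl, imidazole, CH2Cl2, 25 °C
Reagents that add atoms: tert-butyl(chloro)diphenylsilane, CC(C)(C)[Si](Cl)(c1ccccc1)c1ccccc1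
Why: Silylation of the primary allylic alcohol keeps the C6=C7 alkene out of the hydroxyl-directed epoxidation and the hydroxyl out of the Mitsunobu step, and the group survives the acid used next.

**Step 13**
Reactants: 20 tert-butyldiphenylsilyl ether of 19
Product: 21 (2S,3E,7E,10R,11E)-7-{[(tert-butyldiphenylsilyl)oxy]methyl}-12-iodo-3,10-dimethyl-10-(prop-2-en-1-yl)dodeca-3,7,11-triene-1,2-diol
Conditions: AcOH/H2O/THF (3:1:1), 45 °C
Reagents that add atoms: none
Why: Mild acetal hydrolysis frees the glycerate-derived 1,2-diol while the tert-butyldiphenylsilyl ether and iodoalkene are stable.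

**Step 14**
Reactants: 21 (2S,3E,7E,10R,11E)-7-{[(tert-butyldiphenylsilyl)oxy]methyl}-12-iodo-3,10-dimethyl-10-(prop-2-en-1-yl)dodeca-3,7,11-triene-1,2-diol
Product: 23 (2S,3R)-3-[(3E,6R,7E)-3-{[(tert-butyldiphenylsilyl)oxy]methyl}-8-iodo-6-methyl-6-(prop-2-en-1-yl)octa-3,7-dien-1-yl]-2-methyloxirane-2-carbaldehyde, via epoxy diol 22 (not isolated)
Conditions: VO(acac)2 (5 mol %), t-BuOOH (1.3 equiv, decane), CH2Cl2, 0 °C; Me2S; then NaIO4, THF/pH 7 buffer, 0 °C
Reagents that add atoms: tert-butyl hydroperoxide, CC(C)(C)OO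
Why: In the hydroxyl-directed epoxidation, pentavalent vanadium bound to the secondary allylic alkoxide delivers oxygen to the C10=C11 face that keeps the carbinol hydrogen next to the C11 methyl (A(1,2) strain), so the (S)-carbinol gives the erythro epoxide with the target (10R,11S) oxirane configuration; Malaprade cleavage then excises that carbinol and leaves a non-epimerisable quaternary epoxy aldehyde, and no other alkene has a free allylic hydroxyl.

**Step 15**
Reactants: 23 (2S,3R)-3-[(3E,6R,7E)-3-{[(tert-butyldiphenylsilyl)oxy]methyl}-8-iodo-6-methyl-6-(prop-2-en-1-yl)octa-3,7-dien-1-yl]-2-methyloxirane-2-carbaldehyde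
Product: 24 (1R,2R,3E,5R,7E,11R)-8-{[(tert-butyldiphenylsilyl)oxy]methyl}-1,5-dimethyl-5-(prop-2-en-1-yl)-12-oxabicyclo[9.1.0]dodeca-3,7-dien-2-ol
Conditions: CrCl2 (20 mol %), NiCl2(dme) (2 mol %), 2,9-dimethyl-1,10-phenanthroline (3 mol %), Cp2ZrCl2 (1.5 equiv), LiCl, Bu4NPF6 (0.1 M), DMF, undivided cell, Al anode, Ni-foam cathode, constant current (about 2.2 F/mol), 23 added by syringe pump to 2 mM, 25 °C; aqueous sodium potassium tartrate work-up
Reagents that add atoms: none
Why: Proposed new method: an electrochemically turned-over chromium/nickel Nozaki–Hiyama–Kishi ring closure onto an α-quaternary α,β-epoxy aldehyde, in which zerovalent nickel inserts into the C–I bond, the alkenyl group passes to trivalent chromium, the alkenylchromium adds to the aldehyde, Cp2ZrCl2 strips the chromium alkoxide and the cathode returns trivalent to divalent chromium, so only catalytic chromium is present at high dilution; the aldehyde should react in the Cornforth arrangement (C=O anti to the oxirane C–O bond) on the face away from C10, giving the erythro (target-numbering 1R) alcohol controlled by the oxirane; the closest known reactions are the intermolecular electrochemical Cr/Ni alkenylation of aldehydes and stoichiometric CrCl2/NiCl2 macrocyclisations, neither shown for an 11-membered carbocycle or an epoxy aldehyde of this kind.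

**Step 16**
Reactants: 24 (1R,2R,3E,5R,7E,11R)-8-{[(tert-butyldiphenylsilyl)oxy]methyl}-1,5-dimethyl-5-(prop-2-en-1-yl)-12-oxabicyclo[9.1.0]dodeca-3,7-dien-2-ol; 25 3-methylbut-2-enoic acid
Product: 26 (1S,2S,3E,5R,7E,11R)-8-{[(tert-butyldiphenylsilyl)oxy]methyl}-1,5-dimethyl-5-(prop-2-en-1-yl)-12-oxabicyclo[9.1.0]dodeca-3,7-dien-2-yl 3-methylbut-2-enoate
Conditions: 25 (3 equiv), PPh3 (3 equiv), diisopropyl azodicarboxylate (3 equiv), toluene, 0 → 25 °C
Reagents that add atoms: none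
Why: Mitsunobu esterification displaces the activated allylic C1 oxygen by SN2 with clean inversion (erythro to threo, giving 1S as in the target) and installs the ester in the same step; SN2' attack at C3 is blocked by the adjacent quaternary C4.

**Step 17**
Reactants: 26 (1S,2S,3E,5R,7E,11R)-8-{[(tert-butyldiphenylsilyl)oxy]methyl}-1,5-dimethyl-5-(prop-2-en-1-yl)-12-oxabicyclo[9.1.0]dodeca-3,7-dien-2-yl 3-methylbut-2-enoate; 27 2-methylbut-3-en-2-ol
Product: 28 (1S,2S,3E,5R,7E,11R)-8-{[(tert-butyldiphenylsilyl)oxy]methyl}-5-[(2E)-4-hydroxy-4-methylpent-2-en-1-yl]-1,5-dimethyl-12-oxabicyclo[9.1.0]dodeca-3,7-dien-2-yl 3-methylbut-2-enoate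
Conditions: 27 (10 equiv), second-generation Hoveyda–Grubbs catalyst (5 mol %), CH2Cl2, 40 °C
Reagents that add atoms: none
Why: Olefin cross-metathesis of the only terminal alkene with the tertiary allylic alcohol gives the (E)-disubstituted side-chain alkene, while the trisubstituted alkenes and the hindered ring alkene do not react.

**Step 18**
Reactants: 28 (1S,2S,3E,5R,7E,11R)-8-{[(tert-butyldiphenylsilyl)oxy]methyl}-5-[(2E)-4-hydroxy-4-methylpent-2-en-1-yl]-1,5-dimethyl-12-oxabicyclo[9.1.0]dodeca-3,7-dien-2-yl 3-methylbut-2-enoate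
Product: 29 (1S,2S,3E,5R,7E,11R)-8-(hydroxymethyl)-5-[(2E)-4-hydroxy-4-methylpent-2-en-1-yl]-1,5-dimethyl-12-oxabicyclo[9.1.0]dodeca-3,7-dien-2-yl 3-methylbut-2-enoate (CNP0248133.1)
Conditions: Bu4NF (3 equiv), AcOH (3 equiv), THF, 0 → 25 °C
Reagents that add atoms: none
Why: Acetic-acid-buffered fluoride desilylation frees the primary allylic alcohol without ester migration, epoxide opening or change at any stereocentre.

## Compound list

1 | (5S)-5-[(triphenylmethoxy)methyl]oxolan-2-one | O=C1CC[C@@H](COC(c2ccccc2)(c2ccccc2)c2ccccc2)O1 | starting material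
2 | (3R,5S)-3-methyl-5-[(triphenylmethoxy)methyl]oxolan-2-one | O=C1O[C@H](COC(c2ccccc2)(c2ccccc2)c2ccccc2)C[C@H]1C | intermediate
3 | (3R,5S)-3-methyl-3-(prop-2-en-1-yl)-5-[(triphenylmethoxy)methyl]oxolan-2-one | O=C1O[C@H](COC(c2ccccc2)(c2ccccc2)c2ccccc2)C[C@@]1(C)CC=C | intermediate
4 | (3R,5S)-3-methyl-3-(prop-2-en-1-yl)-5-[(triphenylmethoxy)methyl]oxolan-2-ol (both anomers) | OC1O[C@H](COC(c2ccccc2)(c2ccccc2)c2ccccc2)C[C@@]1(C)CC=C | intermediate
5 | (2S,4R)-4-ethynyl-4-methyl-1-(triphenylmethoxy)hept-6-en-2-ol | C#C[C@](C)(CC=C)C[C@H](O)COC(c1ccccc1)(c1ccccc1)c1ccccc1 | intermediate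
6 | (2S,4R,5E)-4-methyl-4-(prop-2-en-1-yl)-6-(tributylstannyl)-1-(triphenylmethoxy)hex-5-en-2-ol | CCCC[Sn](CCCC)(CCCC)/C=C/[C@](C)(CC=C)C[C@H](O)COC(c1ccccc1)(c1ccccc1)c1ccccc1 | intermediate
7 | (2S,4R,5E)-6-iodo-4-methyl-4-(prop-2-en-1-yl)-1-(triphenylmethoxy)hex-5-en-2-ol | I/C=C/[C@](C)(CC=C)C[C@H](O)COC(c1ccccc1)(c1ccccc1)c1ccccc1 | intermediate
8 | (2S,4R,5E)-6-iodo-4-methyl-4-(prop-2-en-1-yl)hex-5-ene-1,2-diol | I/C=C/[C@](C)(CC=C)C[C@H](O)CO | intermediate
9 | (3R,4E)-5-iodo-3-methyl-3-(prop-2-en-1-yl)pent-4-enal | I/C=C/[C@](C)(CC=C)CC=O | intermediate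
10 | methyl (4R)-2,2-dimethyl-1,3-dioxolane-4-carboxylate | COC(=O)[C@H]1COC(C)(C)O1 | starting material
11 | (4R)-2,2-dimethyl-1,3-dioxolane-4-carbaldehyde | O=C[C@H]1COC(C)(C)O1 | intermediate
12 | (4S)-4-ethynyl-2,2-dimethyl-1,3-dioxolane | C#C[C@H]1COC(C)(C)O1 | intermediate
13 | {(1E)-2-[(4S)-2,2-dimethyl-1,3-dioxolan-4-yl]prop-1-en-1-yl}dimethylalane | C[Al](C)/C=C(\C)[C@H]1COC(C)(C)O1 | intermediate
14 | (3E)-4-[(4S)-2,2-dimethyl-1,3-dioxolan-4-yl]pent-3-en-1-ol | OCC/C=C(\C)[C@H]1COC(C)(C)O1 | intermediate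
15 | (4S)-4-[(2E)-5-iodopent-2-en-2-yl]-2,2-dimethyl-1,3-dioxolane | ICC/C=C(\C)[C@H]1COC(C)(C)O1 | intermediate
16 | methyl 2-(dimethoxyphosphoryl)acetate (trimethyl phosphonoacetate) | COC(=O)CP(=O)(OC)OC | starting material
17 | methyl (5E)-2-(dimethoxyphosphoryl)-6-[(4S)-2,2-dimethyl-1,3-dioxolan-4-yl]hept-5-enoate (both C2 epimers) | COC(=O)C(CC/C=C(\C)[C@H]1COC(C)(C)O1)P(=O)(OC)OC | intermediate
18 | methyl (2E,5R,6E)-2-{(3E)-4-[(4S)-2,2-dimethyl-1,3-dioxolan-4-yl]pent-3-en-1-yl}-7-iodo-5-methyl-5-(prop-2-en-1-yl)hepta-2,6-dienoate | I/C=C/[C@](C)(CC=C)C/C=C(/C(=O)OC)CC/C=C(\C)[C@H]1COC(C)(C)O1 | intermediate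
19 | (2E,5R,6E)-2-{(3E)-4-[(4S)-2,2-dimethyl-1,3-dioxolan-4-yl]pent-3-en-1-yl}-7-iodo-5-methyl-5-(prop-2-en-1-yl)hepta-2,6-dien-1-ol | I/C=C/[C@](C)(CC=C)C/C=C(/CO)CC/C=C(\C)[C@H]1COC(C)(C)O1 | intermediate
20 | tert-butyldiphenylsilyl ether of 19 | I/C=C/[C@](C)(CC=C)C/C=C(/CO[Si](c1ccccc1)(c1ccccc1)C(C)(C)C)CC/C=C(\C)[C@H]1COC(C)(C)O1 | intermediate
21 | (2S,3E,7E,10R,11E)-7-{[(tert-butyldiphenylsilyl)oxy]methyl}-12-iodo-3,10-dimethyl-10-(prop-2-en-1-yl)dodeca-3,7,11-triene-1,2-diol | I/C=C/[C@](C)(CC=C)C/C=C(/CO[Si](c1ccccc1)(c1ccccc1)C(C)(C)C)CC/C=C(\C)[C@H](O)CO | intermediate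
22 | (1R)-1-{(2R,3R)-3-[(3E,6R,7E)-3-{[(tert-butyldiphenylsilyl)oxy]methyl}-8-iodo-6-methyl-6-(prop-2-en-1-yl)octa-3,7-dien-1-yl]-2-methyloxiran-2-yl}ethane-1,2-diol (same geometry at the carbinol as in 21; the descriptor changes by priority only) | I/C=C/[C@](C)(CC=C)C/C=C(/CO[Si](c1ccccc1)(c1ccccc1)C(C)(C)C)CC[C@H]1O[C@]1(C)[C@H](O)CO | intermediate
23 | (2S,3R)-3-[(3E,6R,7E)-3-{[(tert-butyldiphenylsilyl)oxy]methyl}-8-iodo-6-methyl-6-(prop-2-en-1-yl)octa-3,7-dien-1-yl]-2-methyloxirane-2-carbaldehyde | I/C=C/[C@](C)(CC=C)C/C=C(/CO[Si](c1ccccc1)(c1ccccc1)C(C)(C)C)CC[C@H]1O[C@]1(C)C=O | intermediate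
24 | (1R,2R,3E,5R,7E,11R)-8-{[(tert-butyldiphenylsilyl)oxy]methyl}-1,5-dimethyl-5-(prop-2-en-1-yl)-12-oxabicyclo[9.1.0]dodeca-3,7-dien-2-ol (oxirane geometry as in the target; the descriptor at position 1 is R only because the free hydroxyl changes priorities) | O[C@@H]1/C=C/[C@](C)(CC=C)C/C=C(/CO[Si](c2ccccc2)(c2ccccc2)C(C)(C)C)CC[C@H]2O[C@]12C | intermediate
25 | 3-methylbut-2-enoic acid | CC(C)=CC(=O)O | starting material
26 | (1S,2S,3E,5R,7E,11R)-8-{[(tert-butyldiphenylsilyl)oxy]methyl}-1,5-dimethyl-5-(prop-2-en-1-yl)-12-oxabicyclo[9.1.0]dodeca-3,7-dien-2-yl 3-methylbut-2-enoate | CC(C)=CC(=O)O[C@H]1/C=C/[C@](C)(CC=C)C/C=C(/CO[Si](c2ccccc2)(c2ccccc2)C(C)(C)C)CC[C@H]2O[C@]12C | intermediate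
27 | 2-methylbut-3-en-2-ol | CC(C)(O)C=C | starting material
28 | (1S,2S,3E,5R,7E,11R)-8-{[(tert-butyldiphenylsilyl)oxy]methyl}-5-[(2E)-4-hydroxy-4-methylpent-2-en-1-yl]-1,5-dimethyl-12-oxabicyclo[9.1.0]dodeca-3,7-dien-2-yl 3-methylbut-2-enoate | CC(C)=CC(=O)O[C@H]1/C=C/[C@](C)(C/C=C/C(C)(C)O)C/C=C(/CO[Si](c2ccccc2)(c2ccccc2)C(C)(C)C)CC[C@H]2O[C@]12C | intermediate
29 | (1S,2S,3E,5R,7E,11R)-8-(hydroxymethyl)-5-[(2E)-4-hydroxy-4-methylpent-2-en-1-yl]-1,5-dimethyl-12-oxabicyclo[9.1.0]dodeca-3,7-dien-2-yl 3-methylbut-2-enoate | CC(C)=CC(=O)O[C@H]1/C=C/[C@](C)(C/C=C/C(C)(C)O)C/C=C(/CO)CC[C@H]2O[C@]12C | target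

## Step count and risks

Total step count: 18. Longest linear sequence: 14 steps (steps 1–5, then 10–18).

The three steps most likely to fail:

**Step 15 (the proposed electrochemical ring closure).** Both the yield of an 11-membered closure under catalytic electrochemical turnover and the facial selectivity at C1 are untested. The fallback sets out from 23 and uses known chemistry that no longer relies on the C–C bond-forming event for the C1 configuration. The ring is closed by a stoichiometric Nozaki–Hiyama–Kishi reaction (CrCl2 10 equiv, NiCl2 2 mol %, DMSO/THF, 2 mM, 25 °C), which gives 24 together with its C1 epimer (1R,2S,3E,5R,7E,11R)-8-{[(tert-butyldiphenylsilyl)oxy]methyl}-1,5-dimethyl-5-(prop-2-en-1-yl)-12-oxabicyclo[9.1.0]dodeca-3,7-dien-2-ol F1. The unseparated carbinols are oxidised with Dess–Martin periodinane to the macrocyclic epoxy enone (1S,3E,5R,7E,11R)-8-{[(tert-butyldiphenylsilyl)oxy]methyl}-1,5-dimethyl-5-(prop-2-en-1-yl)-12-oxabicyclo[9.1.0]dodeca-3,7-dien-2-one F2. Chelation-controlled 1,2-reduction with Zn(BH4)2 (Et2O, −20 °C; carbonyl and oxirane oxygens bound to zinc, hydride from the open face) gives the erythro alcohol, and the route is rejoined at 24.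

**Step 16 (Mitsunobu inversion at a hindered allylic carbinol next to a fully substituted oxirane carbon, with a weak acid).** Elimination or incomplete reaction is possible. The fallback sets out from 24 and separates activation from displacement. MsCl and Et3N (CH2Cl2, −30 °C) give the mesylate (1S,2R,3E,5R,7E,11R)-8-{[(tert-butyldiphenylsilyl)oxy]methyl}-1,5-dimethyl-5-(prop-2-en-1-yl)-12-oxabicyclo[9.1.0]dodeca-3,7-dien-2-yl methanesulfonate F3, used crude. Caesium 3-methylbut-2-enoate (made from 25 and Cs2CO3) with 18-crown-6 in toluene at 50 °C displaces it by SN2 with inversion, and the route is rejoined at 26.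

**Step 14 (directed epoxidation of the free 1,2-diol).** The primary hydroxyl could chelate vanadium with the secondary one and erode rate or facial selectivity. The fallback sets out from 21 and masks the primary hydroxyl so that only the secondary allylic alcohol directs. Et3SiCl and 2,6-lutidine (CH2Cl2, −78 °C) give the primary silyl ether (2S,3E,7E,10R,11E)-7-{[(tert-butyldiphenylsilyl)oxy]methyl}-12-iodo-3,10-dimethyl-10-(prop-2-en-1-yl)-1-[(triethylsilyl)oxy]dodeca-3,7,11-trien-2-ol F4. VO(acac)2/t-BuOOH (CH2Cl2, 0 °C) then gives the erythro epoxy alcohol (1R)-1-{(2R,3R)-3-[(3E,6R,7E)-3-{[(tert-butyldiphenylsilyl)oxy]methyl}-8-iodo-6-methyl-6-(prop-2-en-1-yl)octa-3,7-dien-1-yl]-2-methyloxiran-2-yl}-2-[(triethylsilyl)oxy]ethan-1-ol F5. Pyridine-buffered HF·pyridine (THF, 0 °C) removes only the triethylsilyl group, and the route is rejoined at 22, which is cleaved with NaIO4 as in step 14.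

## Further compounds

F1 | step 15 | (1R,2S,3E,5R,7E,11R)-8-{[(tert-butyldiphenylsilyl)oxy]methyl}-1,5-dimethyl-5-(prop-2-en-1-yl)-12-oxabicyclo[9.1.0]dodeca-3,7-dien-2-ol | O[C@H]1/C=C/[C@](C)(CC=C)C/C=C(/CO[Si](c2ccccc2)(c2ccccc2)C(C)(C)C)CC[C@H]2O[C@]12C
F2 | step 15 | (1S,3E,5R,7E,11R)-8-{[(tert-butyldiphenylsilyl)oxy]methyl}-1,5-dimethyl-5-(prop-2-en-1-yl)-12-oxabicyclo[9.1.0]dodeca-3,7-dien-2-one | O=C1/C=C/[C@](C)(CC=C)C/C=C(/CO[Si](c2ccccc2)(c2ccccc2)C(C)(C)C)CC[C@H]2O[C@]12C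
F3 | step 16 | (1S,2R,3E,5R,7E,11R)-8-{[(tert-butyldiphenylsilyl)oxy]methyl}-1,5-dimethyl-5-(prop-2-en-1-yl)-12-oxabicyclo[9.1.0]dodeca-3,7-dien-2-yl methanesulfonate | CS(=O)(=O)O[C@@H]1/C=C/[C@](C)(CC=C)C/C=C(/CO[Si](c2ccccc2)(c2ccccc2)C(C)(C)C)CC[C@H]2O[C@]12C
F4 | step 14 | (2S,3E,7E,10R,11E)-7-{[(tert-butyldiphenylsilyl)oxy]methyl}-12-iodo-3,10-dimethyl-10-(prop-2-en-1-yl)-1-[(triethylsilyl)oxy]dodeca-3,7,11-trien-2-ol | I/C=C/[C@](C)(CC=C)C/C=C(/CO[Si](c1ccccc1)(c1ccccc1)C(C)(C)C)CC/C=C(\C)[C@H](O)CO[Si](CC)(CC)CC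
F5 | step 14 | (1R)-1-{(2R,3R)-3-[(3E,6R,7E)-3-{[(tert-butyldiphenylsilyl)oxy]methyl}-8-iodo-6-methyl-6-(prop-2-en-1-yl)octa-3,7-dien-1-yl]-2-methyloxiran-2-yl}-2-[(triethylsilyl)oxy]ethan-1-ol | I/C=C/[C@](C)(CC=C)C/C=C(/CO[Si](c1ccccc1)(c1ccccc1)C(C)(C)C)CC[C@H]1O[C@]1(C)[C@H](O)CO[Si](CC)(CC)CC
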